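**Plan**

1. Retrosynthesis: after O-demethylation, the lactone ring of the 8-oxygenated 3,4-dihydroisocoumarin is cut in one operation at C4–C4a, C1–C8a and C1–O2, giving 2-iodoanisole, CO and (R)-2-[(Z)-pentadec-6-enyl]oxirane.
2. Enabling feature: the C8 oxygen, the carbonyl-bearing C8a and the CH2-bearing C4a are three adjacent carbons of the benzene ring, and O2–C3–C4 is a terminal epoxide in disguise. An aryl iodide with one blocked ortho position and one free ortho C–H is what a palladium/norbornene (Catellani-type) relay needs.
3. The epoxide is cut between the first and second carbons of the side chain (alkyl Grignard reagent plus (R)-epichlorohydrin) and at the propargylic bond of an alkyne precursor (dec-1-yne plus 1-bromo-4-chlorobutane).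
4. Forward: acetylide alkylation, semihydrogenation, Grignard opening of epichlorohydrin and oxirane closure give the epoxide; the key annulation then builds the lactone ring on the purchased benzene ring, and demethylation frees the phenol.
5. Stereochemistry: C3 (R) is bought as (R)-epichlorohydrin and its C–O bond is never broken; the Z-alkene comes from syn addition of H2 to the alkyne.

Key step: step 5

Assumption: the organopalladium species 12 and 13 of step 5 are turnover intermediates of the catalytic cycle and are drawn without their phosphine ligand.

**Route**

Step 1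
Reactants: 1 dec-1-yne; 2 1-bromo-4-chlorobutane
Product: 4 1-chlorotetradec-5-yne, via dec-1-ynyllithium 3 (not isolated)
Conditions: n-BuLi, THF, −78 °C; then 2, DMPU, −78 °C to rt
Reagents that add atoms: none
Why: Acetylide alkylation, in which the lithium acetylide displaces bromide by SN2 much faster than chloride, so the chloride end is kept for step 3.

Step 2
Reactants: 4 1-chlorotetradec-5-yne
Product: 5 (Z)-1-chlorotetradec-5-ene
Conditions: H2 (1 atm), Pd/CaCO3 poisoned with Pb(OAc)2 (Lindlar catalyst), quinoline, hexane, rt
Reagents that add atoms: none
Why: Lindlar semihydrogenation delivers both hydrogen atoms to one face of the alkyne on the poisoned palladium surface, which sets the Z-alkene, and the primary alkyl chloride is inert.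

Step 3
Reactants: 5 (Z)-1-chlorotetradec-5-ene; 6 (R)-epichlorohydrin
Product: 9 (2R,8Z)-1-chloroheptadec-8-en-2-ol, via (Z)-tetradec-5-enylmagnesium chloride 7 (not isolated), via chloromagnesium alkoxide 8 (not isolated)
Conditions: Mg turnings, I2 (cat.), THF, 50 °C; then CuI (10 mol%), 6, THF, −40 °C to 0 °C; then 1 M HCl
Reagents that add atoms: none
Why: Copper-catalysed Grignard opening of an epoxide at its unsubstituted carbon (SN2) is faster than chloride displacement, so no bond at the stereocenter of 6 is broken and it is carried into 9 as R.

Step 4
Reactants: 9 (2R,8Z)-1-chloroheptadec-8-en-2-ol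
Product: 10 (R)-2-[(Z)-pentadec-6-en-1-yl]oxirane
Conditions: powdered NaOH, Et2O, rt
Reagents that add atoms: none
Why: Intramolecular Williamson etherification (3-exo-tet) closes the oxirane at the CH2Cl carbon, so the configuration at the carbinol carbon is retained.

Step 5
Reactants: 10 (R)-2-[(Z)-pentadec-6-en-1-yl]oxirane; 11 2-iodoanisole
Product: 14 (3R)-8-methoxy-3-[(6Z)-pentadec-6-en-1-yl]isochroman-1-one, via arylpalladium alkoxide 12 (not isolated), via acylpalladium alkoxide 13 (not isolated)
Conditions: Pd(OAc)2 (10 mol%), XPhos (20 mol%), potassium 5-norbornene-2-carboxylate (50 mol%), K2CO3 (2 equiv), CO (1 atm, balloon), NMP, 70 °C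
Reagents that add atoms: carbon monoxide, [C-]#[O+]
Why: Proposed new method: the step is a palladium/norbornene (Catellani-type) relay in which zerovalent palladium adds to the C–I bond of 11, norbornene inserts and the free ortho C–H is palladated to an aryl–norbornyl palladacycle of divalent palladium, which opens epoxide 10 at its CH2 carbon by SN2-type oxidative addition to tetravalent palladium and forms the aryl–CH2 bond by reductive elimination; β-carbon elimination then expels norbornene to give 12, CO inserts into the aryl–palladium bond to give 13, and acyl–oxygen reductive elimination releases 14 and zerovalent palladium. The closest known reaction types are the palladium/norbornene ortho-alkylation of aryl iodides by terminal epoxides that ends in ring closure to 2,3-dihydrobenzofurans or isochromans, and the palladium-catalysed alkoxycarbonylation of aryl halides; their union, with CO as the ipso partner and the epoxide-derived alkoxide as the acyl acceptor, is the part without precedent. The only ring closed is the six-membered lactone, by attack of the tethered alkoxide on the acylpalladium carbon (6-exo-trig, as C–O reductive elimination from the seven-membered palladacycle 13). No stereocenter is created: the C–O bond at the stereocenter of 10 is never broken, so C3 of 14 keeps the R configuration. The step needs a single ortho-alkylation, secured by the methoxy group of 11, which blocks the second ortho position and makes norbornene extrusion follow the first alkylation; attack at the unsubstituted epoxide carbon, secured by the steric bias of a monosubstituted oxirane; and norbornene insertion ahead of CO insertion, favoured by the strained alkene, 1 atm of CO and the reversibility of aroylpalladium formation while no alkoxide is at hand. The 1,2-dialkyl Z-alkene is a far poorer insertion partner than norbornene and should pass unchanged.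

Step 6
Reactants: 14 (3R)-8-methoxy-3-[(6Z)-pentadec-6-en-1-yl]isochroman-1-one
Product: 16 (3R)-8-hydroxy-3-[(6Z)-pentadec-6-en-1-yl]isochroman-1-one (CNP0138671.1), via aryloxydichloroborane 15 (not isolated)
Conditions: BCl3 (1 M in CH2Cl2), CH2Cl2, −78 °C to 0 °C; then H2O
Reagents that add atoms: none
Why: Chelation-assisted Lewis-acid ether cleavage, in which BCl3 bridges the lactone carbonyl and the peri-methoxy oxygen and chloride removes the methyl group by SN2, should leave the isolated Z-alkene, the lactone and C3 untouched at low temperature.

**Compound list**

1 | dec-1-yne | CCCCCCCCC#C | starting material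
2 | 1-bromo-4-chlorobutane | ClCCCCBr | starting material
3 | dec-1-ynyllithium (formed in the flask) | CCCCCCCCC#C[Li] | intermediate
4 | 1-chlorotetradec-5-yne | CCCCCCCCC#CCCCCCl | intermediate
5 | (Z)-1-chlorotetradec-5-ene | CCCCCCCC/C=C\CCCCCl | intermediate
6 | (R)-epichlorohydrin, (R)-2-(chloromethyl)oxirane | ClC[C@H]1CO1 | starting material
7 | (Z)-tetradec-5-enylmagnesium chloride (formed in the flask) | CCCCCCCC/C=C\CCCC[Mg]Cl | intermediate
8 | chloromagnesium (2R,8Z)-1-chloroheptadec-8-en-2-olate (formed in the flask) | ClC[C@H](O[Mg]Cl)CCCCC/C=C\CCCCCCCC | intermediate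
9 | (2R,8Z)-1-chloroheptadec-8-en-2-ol | ClC[C@H](O)CCCCC/C=C\CCCCCCCC | intermediate
10 | (R)-2-[(Z)-pentadec-6-en-1-yl]oxirane | CCCCCCCC/C=C\CCCCC[C@@H]1CO1 | intermediate
11 | 2-iodoanisole, 1-iodo-2-methoxybenzene | COc1ccccc1I | starting material
12 | arylpalladium alkoxide, six-membered oxapalladacycle (phosphine omitted, formed in the flask) | COc1cccc2C[C@@H](CCCCC/C=C\CCCCCCCC)O[Pd]c12 | intermediate
13 | acylpalladium alkoxide, seven-membered palladacycle (phosphine omitted, formed in the flask) | COc1cccc2C[C@@H](CCCCC/C=C\CCCCCCCC)O[Pd]C(=O)c12 | intermediate
14 | (3R)-8-methoxy-3-[(6Z)-pentadec-6-en-1-yl]isochroman-1-one | CCCCCCCC/C=C\CCCCC[C@@H]1Cc2cccc(OC)c2C(=O)O1 | intermediate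
15 | (3R)-8-(dichloroboranyloxy)-3-[(6Z)-pentadec-6-en-1-yl]isochroman-1-one (formed in the flask) | CCCCCCCC/C=C\CCCCC[C@@H]1Cc2cccc(OB(Cl)Cl)c2C(=O)O1 | intermediate
16 | (3R)-8-hydroxy-3-[(6Z)-pentadec-6-en-1-yl]isochroman-1-one, CNP0138671.1 | CCCCCCCC/C=C\CCCCC[C@@H]1Cc2cccc(O)c2C(=O)O1 | target

**Step count and risks**

Total step count: 6. Longest linear sequence: 6 steps (1 → 4 → 5 → 9 → 10 → 14 → 16).

Steps most likely to fail:

1. Step 5 (bears the label). CO may be taken up at the wrong point of the relay, either by the first arylpalladium iodide or by the aryl–norbornyl palladacycle before the epoxide is engaged. CO may also saturate palladium and stall the relay, and C–O reductive elimination from 12 to a five-membered cyclic ether may outrun carbonyl insertion. The fallback uses known chemistry and sets out from 10. Directed ortho-metalation of commercial N,N-diethyl-2-methoxybenzamide (s-BuLi, TMEDA, THF, −78 °C) should occur ortho to the amide and give the aryllithium N,N-diethyl-2-lithio-6-methoxybenzamide F1. With BF3·OEt2 at −78 °C this should open 10 at its CH2 carbon, and after an NH4Cl quench give the hydroxy amide N,N-diethyl-2-[(2R,8Z)-2-hydroxyheptadec-8-en-1-yl]-6-methoxybenzamide F2, with the stereocenter untouched. Acid-catalysed lactonisation (camphorsulfonic acid, toluene, 80 °C) expels diethylamine and returns to the route at 14.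

2. Step 3. During magnesium insertion the hex-5-enyl-type radical may close to a cyclopentane, Wurtz coupling may consume the chloride, and the chloro alkoxide may close to the epoxide in the flask and take up a second Grignard equivalent. The fallback avoids the Grignard reagent and sets out from 1. Dec-1-ynyllithium 3 is alkylated with 7-bromohept-1-ene (THF, DMPU) to give heptadec-1-en-8-yne F3. Epoxidation with mCPBA (CH2Cl2, 0 °C) at the terminal alkene, which reacts faster than the alkyne, gives racemic 2-(pentadec-6-yn-1-yl)oxirane F4. Jacobsen hydrolytic kinetic resolution (0.55 equiv H2O, the enantiomer of the (salen)Co(OAc) catalyst that hydrolyses the S epoxide faster) leaves (R)-2-(pentadec-6-yn-1-yl)oxirane F5 and removes the S epoxide as its diol. Lindlar semihydrogenation as in step 2 returns to the route at 10.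

3. Step 6. The Lewis acid or the HCl it releases may add to the alkene or isomerise it from Z to E, and the lactone may open under forcing conditions. The fallback changes the protecting group and sets out from 10. Commercial 2-iodophenol is protected (NaH, chloromethyl methyl ether, THF, 0 °C) as 1-iodo-2-(methoxymethoxy)benzene F6. F6 is joined with 10 and CO under the conditions of step 5 to give (3R)-8-(methoxymethoxy)-3-[(6Z)-pentadec-6-en-1-yl]isochroman-1-one F7. Mild acetal hydrolysis (2 M HCl, THF, 40 °C) returns to the route at 16 without any Lewis acid.

**Further compounds**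

F1 | step 5 | N,N-diethyl-2-lithio-6-methoxybenzamide | CCN(CC)C(=O)c1c([Li])cccc1OC
F2 | step 5 | N,N-diethyl-2-[(2R,8Z)-2-hydroxyheptadec-8-en-1-yl]-6-methoxybenzamide | CCN(CC)C(=O)c1c(OC)cccc1C[C@H](O)CCCCC/C=C\CCCCCCCC
F3 | step 3 | heptadec-1-en-8-yne | C=CCCCCCC#CCCCCCCCC
F4 | step 3 | racemic 2-(pentadec-6-yn-1-yl)oxirane | CCCCCCCCC#CCCCCCC1CO1
F5 | step 3 | (R)-2-(pentadec-6-yn-1-yl)oxirane | CCCCCCCCC#CCCCCC[C@@H]1CO1
F6 | step 6 | 1-iodo-2-(methoxymethoxy)benzene | COCOc1ccccc1I
F7 | step 6 | (3R)-8-(methoxymethoxy)-3-[(6Z)-pentadec-6-en-1-yl]isochroman-1-one | CCCCCCCC/C=C\CCCCC[C@@H]1Cc2cccc(OCOC)c2C(=O)O1
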